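Ring labels: A and D are the two 4-hydroxy-3-methoxyphenyl rings. B carries the bridging CH2 between its OH and its OMe. C carries the same CH2 para to its OH.
Enabling feature: on ring C the CH2 is para to a free OH, so it is a 4-hydroxybenzyl unit and a latent para-quinone methide, the likely biosynthetic electrophile. On ring B the partner carbon lies between two C–O carbons, so it is C2 of a cyclohexane-1,3-dione, the only nucleophilic carbon of that ring at the dihydroresorcinol oxidation level.
Cuts: (i) bridge CH2–C(ring B), giving the para-quinone methide of the C/D half and the 5-substituted cyclohexane-1,3-dione of the A/B half; (ii) the ArCH2–CH2Ar bond of the C/D half (lateral alkylation of an orsellinate); (iii) the A/B ethano link (HWE olefination and hydrogenation), with the dione coming from Birch reduction of the 3,5-dimethoxyarene.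
Forward order: C/D half (steps 1–6), A/B half (steps 7–9), union (step 10). Ring B is then returned to the aromatic level by mono-O-methyl enol ether formation (step 11), dehydrogenation (step 12) and debenzylation (step 13).
Stereochemistry: the target has no stereogenic element. The only stereocentre on the way (C5 of cyclohexenone 19) is racemic and is erased in step 12.

Key step: step 10

Remark on the chemistry: the target is achiral (no stereocentre, no hindered axis), so the single species drawn is reached without any enantioselective step.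

Step 1
Reactants: 1 methyl 2,4-dihydroxy-6-methylbenzoate (methyl orsellinate)
Product: 2 methyl 2-hydroxy-6-methyl-4-[(triisopropylsilyl)oxy]benzoate
Conditions: TIPSCl (1.05 equiv), imidazole, DMF, 0 °C to rt
Reagents that add atoms: triisopropylsilyl chloride, CC(C)[Si](Cl)(C(C)C)C(C)C
Why: Selective phenol silylation should occur only at the free 4-OH, because the 2-OH is hydrogen-bonded to and flanked by the ester, and the TIPS ether later serves as the fluoride trigger on ring C.

Step 2
Reactants: 2 methyl 2-hydroxy-6-methyl-4-[(triisopropylsilyl)oxy]benzoate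
Product: 3 methyl 2-methoxy-6-methyl-4-[(triisopropylsilyl)oxy]benzoate
Conditions: MeI, K2CO3 (anhydrous), acetone, reflux
Reagents that add atoms: iodomethane, CI
Why: Williamson O-methylation of the remaining chelated phenol is standard for orsellinates, and the bulky aryl TIPS ether should survive anhydrous carbonate in acetone.

Step 3
Reactants: 4 [4-(benzyloxy)-3-methoxyphenyl]methanol
Product: 5 1-(benzyloxy)-4-(bromomethyl)-2-methoxybenzene
Conditions: PBr3, Et2O, 0 °C
Reagents that add atoms: phosphorus tribromide, BrP(Br)Br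
Why: Bromination of a primary benzylic alcohol through its phosphite ester (SN2) is routine and leaves the aryl ethers untouched.

Step 4
Reactants: 3 methyl 2-methoxy-6-methyl-4-[(triisopropylsilyl)oxy]benzoate; 5 1-(benzyloxy)-4-(bromomethyl)-2-methoxybenzene
Product: 7 methyl 2-{2-[4-(benzyloxy)-3-methoxyphenyl]ethyl}-6-methoxy-4-[(triisopropylsilyl)oxy]benzoate, via benzylic lithium species of the toluate 6 (not isolated)
Conditions: LDA, THF, −78 °C; then 5, −78 to −20 °C
Reagents that add atoms: none
Why: Lateral lithiation of an ortho-toluate gives an ester-stabilised benzylic anion that should be alkylated (SN2) by the reactive benzylic bromide, while low temperature and the doubly ortho-substituted ester hold back self-condensation.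

Step 5
Reactants: 7 methyl 2-{2-[4-(benzyloxy)-3-methoxyphenyl]ethyl}-6-methoxy-4-[(triisopropylsilyl)oxy]benzoate
Product: 8 (2-{2-[4-(benzyloxy)-3-methoxyphenyl]ethyl}-6-methoxy-4-[(triisopropylsilyl)oxy]phenyl)methanol
Conditions: DIBAL-H (3 equiv), CH2Cl2, −78 to 0 °C; Rochelle salt work-up
Reagents that add atoms: none
Why: Hydride reduction of the hindered ester to the primary alcohol is standard, and DIBAL-H tolerates aryl silyl and benzyl ethers.

Step 6
Reactants: 8 (2-{2-[4-(benzyloxy)-3-methoxyphenyl]ethyl}-6-methoxy-4-[(triisopropylsilyl)oxy]phenyl)methanol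
Product: 9 (2-{2-[4-(benzyloxy)-3-methoxyphenyl]ethyl}-6-methoxy-4-[(triisopropylsilyl)oxy]phenyl)methyl acetate
Conditions: Ac2O, pyridine, DMAP (cat.), CH2Cl2, 0 °C to rt
Reagents that add atoms: acetic anhydride, CC(=O)OC(C)=O
Why: DMAP-catalysed acylation installs the leaving group for the later 1,6-elimination, and the basic medium protects the acid-labile electron-rich benzylic system.

Step 7
Reactants: 10 diethyl (3,5-dimethoxybenzyl)phosphonate; 11 4-(benzyloxy)-3-methoxybenzaldehyde
Product: 12 (E)-1-(benzyloxy)-4-[2-(3,5-dimethoxyphenyl)ethenyl]-2-methoxybenzene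
Conditions: KOt-Bu added to both partners, THF, 0 °C to rt
Reagents that add atoms: none
Why: Horner–Wadsworth–Emmons olefination of a non-enolisable aldehyde should give the E-stilbene, whose geometry does not matter because the alkene is saturated in step 8.

Step 8
Reactants: 12 (E)-1-(benzyloxy)-4-[2-(3,5-dimethoxyphenyl)ethenyl]-2-methoxybenzene
Product: 13 4-[2-(3,5-dimethoxyphenyl)ethyl]-2-methoxyphenol
Conditions: H2 (1 atm), 10% Pd/C, EtOAc–EtOH, rt
Reagents that add atoms: none
Why: Catalytic hydrogenation saturates the stilbene and hydrogenolyses the benzyl ether in one operation, freeing the ring-A phenol that shields this ring in step 9.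

Step 9
Reactants: 13 4-[2-(3,5-dimethoxyphenyl)ethyl]-2-methoxyphenol
Product: 15 5-[2-(4-hydroxy-3-methoxyphenyl)ethyl]cyclohexane-1,3-dione, via bis(enol ether) diene 14 (not isolated)
Conditions: Li, NH3(l), THF, t-BuOH, −78 to −33 °C; NH4Cl; then 1 M HCl, THF, rt
Reagents that add atoms: water, O
Why: In this Birch reduction ring A is present as its lithium phenoxide and should resist electron uptake, while ring B is reduced to the 1,4-diene with both methoxy groups on the remaining double bonds, and acid hydrolysis of this bis(enol ether) gives the symmetrical 1,3-dione.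

Step 10
Reactants: 9 (2-{2-[4-(benzyloxy)-3-methoxyphenyl]ethyl}-6-methoxy-4-[(triisopropylsilyl)oxy]phenyl)methyl acetate; 15 5-[2-(4-hydroxy-3-methoxyphenyl)ethyl]cyclohexane-1,3-dione
Product: 18 2-[(2-{2-[4-(benzyloxy)-3-methoxyphenyl]ethyl}-4-hydroxy-6-methoxyphenyl)methyl]-5-[2-(4-hydroxy-3-methoxyphenyl)ethyl]cyclohexane-1,3-dione, via sodium enolate of the dione 16 (not isolated), via para-quinone methide 17 (not isolated)
Conditions: 15 (1.5 equiv), NaH (1.5 equiv), THF–DMF, 0 °C; add 9; TBAF (1.5 equiv, syringe pump), 0 °C to rt; 1 M HCl quench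
Reagents that add atoms: none
Why: Fluoride removes the TIPS group of 9, the ring-C phenoxide expels the para-benzylic acetate (1,6-elimination), and the para-quinone methide 17 so released in low stationary concentration is attacked at its exocyclic CH2 by C2 of enolate 16 (1,6-conjugate addition), which re-aromatises ring C and forms the CH2–C2 bond. The closest known reaction type is the 1,6-addition of cyclic 1,3-dicarbonyl compounds to para-quinone methides generated in situ from 4-hydroxy- or 4-silyloxybenzyl esters, and the event copies the presumed biosynthetic union of an oxidised C1-substituted gigantol with a second bibenzyl unit. No ring is closed and no lasting stereocentre is made, because 18 is an enolised 2-substituted 1,3-dione whose C2 and C5 become sp2 carbons of ring B in step 12. The site selectivity that an aromatic bibenzyl nucleophile could not give (three activated ring positions) is secured by the oxidation level of 16, whose only nucleophilic carbon is C2 between the two C–O carbons, the future ring-B carbon between OH and OMe. C- versus O-alkylation and mono- versus double alkylation are secured thermodynamically: O-bound and 2,2-disubstituted adducts still hold a 4-hydroxybenzyl group on a good nucleofuge and should revert to 17 under the slight excess of fluoride base, whereas the mono C-adduct leaves the equilibrium as its own enolate. Chemoselectivity rests on the basic medium and the protecting pattern: ring D stays a benzyl ether (no phenoxide ipso-spirocyclisation, no acid-driven Friedel–Crafts closure to a dibenzosuberane), and the ring-A phenol is far less acidic than the dione, so the enolate carbon is the dominant nucleophile.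

Step 11
Reactants: 18 2-[(2-{2-[4-(benzyloxy)-3-methoxyphenyl]ethyl}-4-hydroxy-6-methoxyphenyl)methyl]-5-[2-(4-hydroxy-3-methoxyphenyl)ethyl]cyclohexane-1,3-dione
Product: 19 (±)-2-[(2-{2-[4-(benzyloxy)-3-methoxyphenyl]ethyl}-4-hydroxy-6-methoxyphenyl)methyl]-5-[2-(4-hydroxy-3-methoxyphenyl)ethyl]-3-methoxycyclohex-2-en-1-one
Conditions: HC(OMe)3, TsOH·H2O (cat.), MeOH, rt
Reagents that add atoms: trimethyl orthoformate, COC(OC)OC
Why: Acid-catalysed enol etherification (vinylogous ester formation) touches only the dione and not the phenols, and because the two carbonyl groups are enantiotopic a single constitutional isomer (racemic) should form, which fixes the OH/OMe pattern of ring B.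

Step 12
Reactants: 19 (±)-2-[(2-{2-[4-(benzyloxy)-3-methoxyphenyl]ethyl}-4-hydroxy-6-methoxyphenyl)methyl]-5-[2-(4-hydroxy-3-methoxyphenyl)ethyl]-3-methoxycyclohex-2-en-1-one
Product: 22 2-[(2-{2-[4-(benzyloxy)-3-methoxyphenyl]ethyl}-4-hydroxy-6-methoxyphenyl)methyl]-5-[2-(4-hydroxy-3-methoxyphenyl)ethyl]-3-methoxyphenol, via tris(trimethylsilyl) silyloxydiene 20 (not isolated), via bis(trimethylsilyl) ether of the new phenol 21 (not isolated)
Conditions: TMSOTf, Et3N, CH2Cl2, 0 °C; solvent switch; Pd(OAc)2 (1.1 equiv), MeCN, rt; then 1 M HCl, THF, rt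
Reagents that add atoms: none
Why: Soft enolisation masks both free phenols as TMS ethers and turns the vinylogous ester into a silyloxydiene (either regioisomer converges on the same arene), Saegusa–Ito oxidation (Pd(II) enolate, β-hydride elimination of C5–H) gives a cyclohexadienone that tautomerises to the ring-B phenol and erases the C5 stereocentre, and dilute acid removes the TMS groups.

Step 13
Reactants: 22 2-[(2-{2-[4-(benzyloxy)-3-methoxyphenyl]ethyl}-4-hydroxy-6-methoxyphenyl)methyl]-5-[2-(4-hydroxy-3-methoxyphenyl)ethyl]-3-methoxyphenol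
Product: 23 2-({4-hydroxy-2-[2-(4-hydroxy-3-methoxyphenyl)ethyl]-6-methoxyphenyl}methyl)-5-[2-(4-hydroxy-3-methoxyphenyl)ethyl]-3-methoxyphenol (target)
Conditions: H2 (1 atm), 10% Pd/C, EtOAc–MeOH, rt
Reagents that add atoms: none
Why: Hydrogenolysis of the last aryl benzyl ether under neutral conditions should leave the diarylmethane, the ethano links and the methyl ethers untouched.

Compound list
1 | methyl 2,4-dihydroxy-6-methylbenzoate (methyl orsellinate) | COC(=O)c1c(C)cc(O)cc1O | starting material
2 | methyl 2-hydroxy-6-methyl-4-[(triisopropylsilyl)oxy]benzoate | COC(=O)c1c(C)cc(O[Si](C(C)C)(C(C)C)C(C)C)cc1O | intermediate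
3 | methyl 2-methoxy-6-methyl-4-[(triisopropylsilyl)oxy]benzoate | COC(=O)c1c(C)cc(O[Si](C(C)C)(C(C)C)C(C)C)cc1OC | intermediate
4 | [4-(benzyloxy)-3-methoxyphenyl]methanol | COc1cc(CO)ccc1OCc1ccccc1 | starting material
5 | 1-(benzyloxy)-4-(bromomethyl)-2-methoxybenzene | COc1cc(CBr)ccc1OCc1ccccc1 | intermediate
6 | benzylic lithium species of 3 (lithiated at the 6-methyl group) | [Li]Cc1cc(O[Si](C(C)C)(C(C)C)C(C)C)cc(OC)c1C(=O)OC | intermediate
7 | methyl 2-{2-[4-(benzyloxy)-3-methoxyphenyl]ethyl}-6-methoxy-4-[(triisopropylsilyl)oxy]benzoate | COC(=O)c1c(CCc2ccc(OCc3ccccc3)c(OC)c2)cc(O[Si](C(C)C)(C(C)C)C(C)C)cc1OC | intermediate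
8 | (2-{2-[4-(benzyloxy)-3-methoxyphenyl]ethyl}-6-methoxy-4-[(triisopropylsilyl)oxy]phenyl)methanol | OCc1c(CCc2ccc(OCc3ccccc3)c(OC)c2)cc(O[Si](C(C)C)(C(C)C)C(C)C)cc1OC | intermediate
9 | (2-{2-[4-(benzyloxy)-3-methoxyphenyl]ethyl}-6-methoxy-4-[(triisopropylsilyl)oxy]phenyl)methyl acetate | CC(=O)OCc1c(CCc2ccc(OCc3ccccc3)c(OC)c2)cc(O[Si](C(C)C)(C(C)C)C(C)C)cc1OC | intermediate
10 | diethyl (3,5-dimethoxybenzyl)phosphonate | CCOP(=O)(Cc1cc(OC)cc(OC)c1)OCC | starting material
11 | 4-(benzyloxy)-3-methoxybenzaldehyde | COc1cc(C=O)ccc1OCc1ccccc1 | starting material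
12 | (E)-1-(benzyloxy)-4-[2-(3,5-dimethoxyphenyl)ethenyl]-2-methoxybenzene | COc1cc(/C=C/c2ccc(OCc3ccccc3)c(OC)c2)cc(OC)c1 | intermediate
13 | 4-[2-(3,5-dimethoxyphenyl)ethyl]-2-methoxyphenol | COc1cc(CCc2ccc(O)c(OC)c2)cc(OC)c1 | intermediate
14 | 4-[2-(3,5-dimethoxycyclohexa-2,5-dien-1-yl)ethyl]-2-methoxyphenol | COC1=CC(CCc2ccc(O)c(OC)c2)C=C(OC)C1 | intermediate
15 | 5-[2-(4-hydroxy-3-methoxyphenyl)ethyl]cyclohexane-1,3-dione | O=C1CC(CCc2ccc(O)c(OC)c2)CC(=O)C1 | intermediate
16 | sodium enolate of 15 | [Na+].[O-]C1=CC(=O)CC(CCc2ccc(O)c(OC)c2)C1 | intermediate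
17 | 3-{2-[4-(benzyloxy)-3-methoxyphenyl]ethyl}-5-methoxy-4-methylidenecyclohexa-2,5-dien-1-one (para-quinone methide) | C=C1C(CCc2ccc(OCc3ccccc3)c(OC)c2)=CC(=O)C=C1OC | intermediate
18 | 2-[(2-{2-[4-(benzyloxy)-3-methoxyphenyl]ethyl}-4-hydroxy-6-methoxyphenyl)methyl]-5-[2-(4-hydroxy-3-methoxyphenyl)ethyl]cyclohexane-1,3-dione (drawn as diketo tautomer, largely enolised) | O=C1CC(CCc2ccc(O)c(OC)c2)CC(=O)C1Cc1c(CCc2ccc(OCc3ccccc3)c(OC)c2)cc(O)cc1OC | intermediate
19 | (±)-2-[(2-{2-[4-(benzyloxy)-3-methoxyphenyl]ethyl}-4-hydroxy-6-methoxyphenyl)methyl]-5-[2-(4-hydroxy-3-methoxyphenyl)ethyl]-3-methoxycyclohex-2-en-1-one (racemic) | COC1=C(Cc2c(CCc3ccc(OCc4ccccc4)c(OC)c3)cc(O)cc2OC)C(=O)CC(CCc2ccc(O)c(OC)c2)C1 | intermediate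
20 | silyloxydiene of 19 with OTMS at C1 and on rings A and C (racemic) | COC1=C(Cc2c(CCc3ccc(OCc4ccccc4)c(OC)c3)cc(O[Si](C)(C)C)cc2OC)C(O[Si](C)(C)C)=CC(CCc2ccc(O[Si](C)(C)C)c(OC)c2)C1 | intermediate
21 | bis(trimethylsilyl) ether of 22 (OTMS on rings A and C, free OH on ring B) | COc1cc(CCc2cc(O)c(Cc3c(CCc4ccc(OCc5ccccc5)c(OC)c4)cc(O[Si](C)(C)C)cc3OC)c(OC)c2)ccc1O[Si](C)(C)C | intermediate
22 | 2-[(2-{2-[4-(benzyloxy)-3-methoxyphenyl]ethyl}-4-hydroxy-6-methoxyphenyl)methyl]-5-[2-(4-hydroxy-3-methoxyphenyl)ethyl]-3-methoxyphenol | COc1cc(CCc2cc(O)c(Cc3c(CCc4ccc(OCc5ccccc5)c(OC)c4)cc(O)cc3OC)c(OC)c2)ccc1O | intermediate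
23 | 2-({4-hydroxy-2-[2-(4-hydroxy-3-methoxyphenyl)ethyl]-6-methoxyphenyl}methyl)-5-[2-(4-hydroxy-3-methoxyphenyl)ethyl]-3-methoxyphenol | COc1cc(CCc2cc(O)c(Cc3c(CCc4ccc(O)c(OC)c4)cc(O)cc3OC)c(OC)c2)ccc1O | target

Total step count: 13. Longest linear sequence: 9 steps (1, 2, 4, 5, 6, 10, 11, 12, 13).

Steps most likely to fail

Step 10. The quinone methide may be consumed by phenoxide attack and self-condensation faster than by the enolate carbon, or alkylation may stall at oxygen if the equilibration is too slow. The fallback replaces the quinone methide addition with a condensation–reduction sequence that forms the same CH2–C2 bond. It sets out from 8 and comes back to the route at 18. Oxidation of 8 with MnO2 in CH2Cl2 should give 2-{2-[4-(benzyloxy)-3-methoxyphenyl]ethyl}-6-methoxy-4-[(triisopropylsilyl)oxy]benzaldehyde F1. An organocatalytic three-component reductive alkylation follows, using F1, 15, L-proline (cat.) and Hantzsch ester in CH2Cl2–EtOH at rt. It runs by Knoevenagel condensation and then conjugate hydride transfer to the arylidene dione, and should give the ring-C TIPS ether of 18 F2. TBAF buffered with AcOH in THF then frees the phenol to give 18.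

Step 12. Silylation may be incomplete, the TMS ethers may be lost before the oxidation, or Pd(II) may engage the free phenols instead of the enol ether. The fallback uses permanent protection and a selenoxide elimination. It sets out from 19 and comes back to the route at 23. Benzylation of both phenols (BnBr, K2CO3, DMF) should give the tris(benzyl ether) of the cyclohexenone F3. Kinetic deprotonation with LDA in THF at −78 °C and trapping with PhSeCl should give the 6-(phenylselanyl) ketone F4, with selenium anti to the C5 side chain. Oxidation with H2O2 and pyridine in CH2Cl2 at 0 °C triggers syn elimination of the selenoxide, and tautomerisation gives the tris(benzyl ether) of the target with free ring-B OH F5. Hydrogenolysis (H2, Pd/C) removes all three benzyl groups to give 23.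

Step 9. The lithium phenoxide may dissolve poorly in ammonia. Ring B may be over-reduced or lose a methoxy group reductively, and ring A may be partly reduced. The fallback reaches the dione by catalytic partial hydrogenation of a resorcinol instead of dissolving-metal reduction. It sets out from 5 and comes back to the route at 15. Heating 5 with triethyl phosphite (Michaelis–Arbuzov) should give diethyl [4-(benzyloxy)-3-methoxybenzyl]phosphonate F6. HWE olefination with purchased 3,5-bis(benzyloxy)benzaldehyde F7 (KOt-Bu, THF) should give (E)-1-(benzyloxy)-4-{2-[3,5-bis(benzyloxy)phenyl]ethenyl}-2-methoxybenzene F8. Hydrogenation (H2, Pd/C) saturates the alkene and removes the three benzyl groups to give 5-[2-(4-hydroxy-3-methoxyphenyl)ethyl]benzene-1,3-diol F9. Transfer hydrogenation of the resorcinol ring as its mono-anion (HCO2Na, Pd/C, H2O, about 50 °C) should stop at the stage of the dione enolate, and acidification then gives 15.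

Further compounds
F1 | step 10 | 2-{2-[4-(benzyloxy)-3-methoxyphenyl]ethyl}-6-methoxy-4-[(triisopropylsilyl)oxy]benzaldehyde | O=Cc1c(CCc2ccc(OCc3ccccc3)c(OC)c2)cc(O[Si](C(C)C)(C(C)C)C(C)C)cc1OC
F2 | step 10 | ring-C TIPS ether of 18 | O=C1CC(CCc2ccc(O)c(OC)c2)CC(=O)C1Cc1c(CCc2ccc(OCc3ccccc3)c(OC)c2)cc(O[Si](C(C)C)(C(C)C)C(C)C)cc1OC
F3 | step 12 | tris(benzyl ether) of the cyclohexenone (19 benzylated on rings A and C, racemic) | COC1=C(Cc2c(CCc3ccc(OCc4ccccc4)c(OC)c3)cc(OCc3ccccc3)cc2OC)C(=O)CC(CCc2ccc(OCc3ccccc3)c(OC)c2)C1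
F4 | step 12 | 6-(phenylselanyl) ketone derived from F3 (racemic, selenium expected trans to the C5 side chain) | COC1=C(Cc2c(CCc3ccc(OCc4ccccc4)c(OC)c3)cc(OCc3ccccc3)cc2OC)C(=O)C([Se]c2ccccc2)C(CCc2ccc(OCc3ccccc3)c(OC)c2)C1
F5 | step 12 | tris(benzyl ether) of the target with free ring-B OH | COc1cc(CCc2cc(O)c(Cc3c(CCc4ccc(OCc5ccccc5)c(OC)c4)cc(OCc4ccccc4)cc3OC)c(OC)c2)ccc1OCc1ccccc1
F6 | step 9 | diethyl [4-(benzyloxy)-3-methoxybenzyl]phosphonate | CCOP(=O)(Cc1ccc(OCc2ccccc2)c(OC)c1)OCC
F7 | step 9 | 3,5-bis(benzyloxy)benzaldehyde (purchased) | O=Cc1cc(OCc2ccccc2)cc(OCc2ccccc2)c1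
F8 | step 9 | (E)-1-(benzyloxy)-4-{2-[3,5-bis(benzyloxy)phenyl]ethenyl}-2-methoxybenzene | COc1cc(/C=C/c2cc(OCc3ccccc3)cc(OCc3ccccc3)c2)ccc1OCc1ccccc1
F9 | step 9 | 5-[2-(4-hydroxy-3-methoxyphenyl)ethyl]benzene-1,3-diol | COc1cc(CCc2cc(O)cc(O)c2)ccc1O
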